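**Plan**

1. Retrosynthetic cuts, in order: the Z-alkene back to an alkyne and the alkyne–C8 bond of the styryl coumarin (Sonogashira); then the bond from C8 of the second coumarin to ring carbon C1' (key step); then the cyclohexene bonds C1'–C6' and C4'–C5' (Diels–Alder).
2. Enabling feature: C1' is allylic to the ring C2'=C3'(CH3) double bond, so it is the secondary end of an allyl cation whose far end is tertiary. Coumarin C8 lies between O1/C8a and the 7-OMe and para to the 5-OMe, the most nucleophilic and least hindered arene carbon.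
3. Forward: the silyl dienol ether of prenal and methacrolein give the cyclohexene (the only ring made; both coumarins are used intact). CHO becomes ethynyl, 5,7-dimethoxycoumarin is joined at C1', the second coumarin is coupled to the alkyne, and the alkyne is semi-hydrogenated.
4. Stereochemistry: the quaternary C6' comes from the catalyst-controlled Diels–Alder reaction. C1' is set in the key step relative to C6', the arene entering cis to the slim ethynyl group and trans to methyl. The silyloxy centre is ionised, so both of its epimers converge.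
5. Helpers: the silyloxy group is the leaving group. The side chain is held at the alkyne oxidation level for steric control and becomes the Z-alkene by cis-hydrogenation at the end.

Key step: step 4

Assumption: the (S)-diphenylprolinol-derived cationic oxazaborolidine is taken to expose the methacrolein face that gives (1S)-4 (formyl C–H···O binding model); if the sense is opposite, the mirror-image catalyst is used with no other change.

**Route**

Step 1
Reactants: 1 3-methylbut-2-enal (prenal)
Product: 2 (E)-tert-butyl(dimethyl)[(3-methylbuta-1,3-dien-1-yl)oxy]silane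
Conditions: TBSOTf, Et3N, Et2O, 0 °C to rt
Reagents that add atoms: tert-butyldimethylsilyl trifluoromethanesulfonate, CC(C)(C)[Si](C)(C)OS(=O)(=O)C(F)(F)F
Why: Silyl dienol ether formation by soft enolisation: O-silylation of the enal and γ-deprotonation by the amine should give the conjugated dienol ether with the E enol ether geometry.

Step 2
Reactants: 2 (E)-tert-butyl(dimethyl)[(3-methylbuta-1,3-dien-1-yl)oxy]silane; 3 2-methylprop-2-enal (methacrolein)
Product: 4 (1S,2R)-2-[(tert-butyldimethylsilyl)oxy]-1,4-dimethylcyclohex-3-ene-1-carbaldehyde (cis, formyl-endo adduct)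
Conditions: (S)-diphenylprolinol-derived B-(o-tolyl)oxazaborolidine·Tf2NH (20 mol %), CH2Cl2, −78 °C
Reagents that add atoms: none
Why: Catalytic enantioselective Diels–Alder reaction in which the 1-silyloxy and 3-methyl groups of the diene both direct its oxygen-bearing carbon onto the α-carbon of the enal, while the boron-bound s-trans enal is shielded on one face so that the quaternary carbon should form as S; the configuration at the silyloxy carbon (cis drawn, trans epimer also usable) is of no consequence because step 4 ionises it.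

Step 3
Reactants: 4 (1S,2R)-2-[(tert-butyldimethylsilyl)oxy]-1,4-dimethylcyclohex-3-ene-1-carbaldehyde
Product: 5 tert-butyl{[(1R,6R)-6-ethynyl-3,6-dimethylcyclohex-2-en-1-yl]oxy}dimethylsilane
Conditions: dimethyl (1-diazo-2-oxopropyl)phosphonate, K2CO3, MeOH, 0 °C to rt
Reagents that add atoms: dimethyl (1-diazo-2-oxopropyl)phosphonate, CC(=O)C(=[N+]=[N-])P(=O)(OC)OC
Why: Seyferth–Gilbert homologation in the Ohira–Bestmann form, suited to a non-enolisable aldehyde; the quaternary centre cannot epimerise and the silyl ether blocks retro-aldol cleavage (the descriptor changes only through the priority rules).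

Step 4
Reactants: 5 tert-butyl{[(1R,6R)-6-ethynyl-3,6-dimethylcyclohex-2-en-1-yl]oxy}dimethylsilane; 6 5,7-dimethoxy-2H-chromen-2-one (5,7-dimethoxycoumarin, 3 equiv)
Product: 8 8-[(1R,6S)-6-ethynyl-3,6-dimethylcyclohex-2-en-1-yl]-5,7-dimethoxy-2H-chromen-2-one, via cyclohexenyl allyl cation 7 (not isolated)
Conditions: Bi(OTf)3 (10 mol %), (CF3)2CHOH/CH2Cl2, 0 °C
Reagents that add atoms: none
Why: The acid in the ionising solvent activates the allylic silyl ether of either epimer of 5, loss of silanol gives allyl cation 7 (charge shared by the secondary carbon next to the quaternary centre and the tertiary methyl-bearing carbon), C8 of 6 attacks the secondary terminus, and loss of the C8 proton restores the coumarin. The closest known reaction types are the acid-catalysed Friedel–Crafts allylation of resorcinols with p-mentha-2,8-dien-1-ol (the cannabidiol coupling) and the Bi(OTf)3-catalysed arylation of allylic silyl ethers. No ring is closed. The new stereocentre is controlled by the adjacent quaternary carbon: the arene should enter pseudoaxially on the face that carries the slim ethynyl group (A value about 0.4 kcal/mol, against 1.7 for methyl), staying gauche to ethynyl and anti to methyl, and this isomer is also the more stable one if the alkylation equilibrates. The step needs site selectivity on the cation (secondary over tertiary terminus, since attack at the tertiary end would build a fully substituted benzylic carbon between two ortho oxygens), site selectivity on the arene (C8 over C6, C8 being para to the 5-OMe and flanked by only one methoxy group) and the facial selectivity above; elimination to dienes is reversible under the acid and the excess of 6 should outcompete it.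

Step 5
Reactants: 6 5,7-dimethoxy-2H-chromen-2-one
Product: 9 8-iodo-5,7-dimethoxy-2H-chromen-2-one
Conditions: NIS, TFA (cat.), MeCN, rt
Reagents that add atoms: N-iodosuccinimide, O=C1CCC(=O)N1I
Why: Electrophilic aromatic iodination, expected at C8 for the same electronic and steric reasons as in step 4; a minor 6-iodo isomer would be removed by crystallisation.

Step 6
Reactants: 8 8-[(1R,6S)-6-ethynyl-3,6-dimethylcyclohex-2-en-1-yl]-5,7-dimethoxy-2H-chromen-2-one; 9 8-iodo-5,7-dimethoxy-2H-chromen-2-one
Product: 10 8-{[(1S,2R)-2-(5,7-dimethoxy-2-oxo-2H-chromen-8-yl)-1,4-dimethylcyclohex-3-en-1-yl]ethynyl}-5,7-dimethoxy-2H-chromen-2-one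
Conditions: PdCl2(PPh3)2 (5 mol %), CuI (10 mol %), Et3N, DMF, 60 °C, degassed
Reagents that add atoms: none
Why: Sonogashira coupling of a terminal alkyne with an electron-rich aryl iodide, which tolerates both lactones and touches no stereocentre.

Step 7
Reactants: 10 8-{[(1S,2R)-2-(5,7-dimethoxy-2-oxo-2H-chromen-8-yl)-1,4-dimethylcyclohex-3-en-1-yl]ethynyl}-5,7-dimethoxy-2H-chromen-2-one
Product: 11 8-[(1R,6R)-6-[(Z)-2-(5,7-dimethoxy-2-oxo-2H-chromen-8-yl)ethenyl]-3,6-dimethylcyclohex-2-en-1-yl]-5,7-dimethoxy-2H-chromen-2-one (target)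
Conditions: H2 (1 atm), Pd/CaCO3 poisoned with Pb(OAc)2, quinoline, EtOAc, rt
Reagents that add atoms: none
Why: Lindlar semi-hydrogenation adds H2 syn to the alkyne and should give the Z-alkene, leaving the trisubstituted ring alkene and the coumarin C3=C4 bonds untouched.

**Compound list**

1 | 3-methylbut-2-enal | CC(C)=CC=O | starting material
2 | (E)-tert-butyl(dimethyl)[(3-methylbuta-1,3-dien-1-yl)oxy]silane | C=C(C)/C=C/O[Si](C)(C)C(C)(C)C | intermediate
3 | 2-methylprop-2-enal | CC(=C)C=O | starting material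
4 | (1S,2R)-2-[(tert-butyldimethylsilyl)oxy]-1,4-dimethylcyclohex-3-ene-1-carbaldehyde | O=C[C@@]1(C)CCC(C)=C[C@H]1O[Si](C)(C)C(C)(C)C | intermediate
5 | tert-butyl{[(1R,6R)-6-ethynyl-3,6-dimethylcyclohex-2-en-1-yl]oxy}dimethylsilane | C#C[C@@]1(C)CCC(C)=C[C@H]1O[Si](C)(C)C(C)(C)C | intermediate
6 | 5,7-dimethoxy-2H-chromen-2-one | COc1cc(OC)c2ccc(=O)oc2c1 | starting material
7 | 6-ethynyl-3,6-dimethylcyclohex-2-en-1-yl cation, quaternary carbon configured as in 5 | C#C[C@@]1(C)CCC(C)=C[CH+]1 | intermediate (not isolated)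
8 | 8-[(1R,6S)-6-ethynyl-3,6-dimethylcyclohex-2-en-1-yl]-5,7-dimethoxy-2H-chromen-2-one | C#C[C@@]1(C)CCC(C)=C[C@H]1c1c(OC)cc(OC)c2ccc(=O)oc12 | intermediate
9 | 8-iodo-5,7-dimethoxy-2H-chromen-2-one | COc1cc(OC)c2ccc(=O)oc2c1I | intermediate
10 | 8-{[(1S,2R)-2-(5,7-dimethoxy-2-oxo-2H-chromen-8-yl)-1,4-dimethylcyclohex-3-en-1-yl]ethynyl}-5,7-dimethoxy-2H-chromen-2-one | COc1cc(OC)c2ccc(=O)oc2c1C#C[C@@]1(C)CCC(C)=C[C@H]1c1c(OC)cc(OC)c2ccc(=O)oc12 | intermediate
11 | 8-[(1R,6R)-6-[(Z)-2-(5,7-dimethoxy-2-oxo-2H-chromen-8-yl)ethenyl]-3,6-dimethylcyclohex-2-en-1-yl]-5,7-dimethoxy-2H-chromen-2-one | COc1cc(OC)c2ccc(=O)oc2c1/C=C\[C@@]1(C)CCC(C)=C[C@H]1c1c(OC)cc(OC)c2ccc(=O)oc12 | target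

**Count and risks**

Total step count: 7. Longest linear sequence: 6 (steps 1, 2, 3, 4, 6, 7).

Steps most likely to fail:

1. Step 4. What may go wrong: weak facial discrimination between the ethynyl and methyl faces of the cation, slow capture by the only moderately nucleophilic coumarin so that elimination and oligomerisation take over, or alkylation through C6 of the coumarin. The fallback makes the arylation intramolecular; it sets out from 4 and comes back at 8. Aldehyde 4 is oxidised (NaClO2, NaH2PO4, 2-methylbut-2-ene, t-BuOH/H2O) to (1S,2R)-2-[(tert-butyldimethylsilyl)oxy]-1,4-dimethylcyclohex-3-ene-1-carboxylic acid F1. Esterification with 3,5-dimethoxyphenol (EDC·HCl, DMAP, CH2Cl2) gives the 3,5-dimethoxyphenyl ester F2. Under the acid conditions of step 4, without 6, the tethered arene should capture the allyl cation in a Friedel–Crafts closure of a six-membered lactone. The tether reaches only the secondary terminus and only the face of the carboxyl carbon, and the two ortho carbons of the arene are equivalent, so the cis-fused lactone (6aS,10aS)-1,3-dimethoxy-6a,9-dimethyl-6a,7,8,10a-tetrahydro-6H-benzo[c]chromen-6-one F3 should form without relying on the size argument. DIBAL-H (CH2Cl2, −78 °C) gives the lactol (6aS,10aS)-1,3-dimethoxy-6a,9-dimethyl-6a,7,8,10a-tetrahydro-6H-benzo[c]chromen-6-ol F4. The Ohira–Bestmann reagent (K2CO3, MeOH) converts its open hydroxy aldehyde form into 2-[(1R,6S)-6-ethynyl-3,6-dimethylcyclohex-2-en-1-yl]-3,5-dimethoxyphenol F5. Ortho-formylation (MgCl2, Et3N, paraformaldehyde, MeCN, reflux) gives 3-[(1R,6S)-6-ethynyl-3,6-dimethylcyclohex-2-en-1-yl]-2-hydroxy-4,6-dimethoxybenzaldehyde F6. Wittig olefination with Ph3P=CHCO2Et in hot N,N-diethylaniline passes through ethyl 3-{3-[(1R,6S)-6-ethynyl-3,6-dimethylcyclohex-2-en-1-yl]-2-hydroxy-4,6-dimethoxyphenyl}prop-2-enoate F7 and lactonises to 8.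

2. Step 2. What may go wrong: acid-mediated loss of the silyl dienol ether, Mukaiyama-type vinylogous aldol addition in place of cycloaddition, or insufficient enantioface discrimination. The fallback introduces the leaving group after the cycloaddition; it sets out from 3 and comes back at 8. Isoprene and 3 under the same cationic oxazaborolidine (an acid-stable diene in a well-precedented pairing) should give (S)-1,4-dimethylcyclohex-3-ene-1-carbaldehyde F8. Ohira–Bestmann homologation gives (S)-4-ethynyl-1,4-dimethylcyclohex-1-ene F9. m-CPBA (CH2Cl2, 0 °C) gives (4S)-4-ethynyl-1,4-dimethyl-7-oxabicyclo[4.1.0]heptane F10 as both epoxide diastereomers. PhSeNa (from (PhSe)2 and NaBH4, EtOH) opens it at the secondary carbon to (4S)-4-ethynyl-1,4-dimethyl-2-(phenylselanyl)cyclohexan-1-ol F11. H2O2 (THF, 0 °C to rt) oxidises this to (4S)-4-ethynyl-1,4-dimethyl-2-(phenylseleninyl)cyclohexan-1-ol F12, which eliminates syn, away from the carbinol carbon, to (4S)-4-ethynyl-1,4-dimethylcyclohex-2-en-1-ol F13. Under the conditions of step 4 with 6, this tertiary allylic alcohol ionises to the same cation 7 and should give 8.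

3. Step 7. What may go wrong: stalling of the hydrogenation at the doubly hindered alkyne, over-reduction, or Z to E isomerisation on the catalyst. The fallback fixes the Z geometry before the aryl–vinyl bond is made; it sets out from 8 (with 9) and comes back at 11. NIS and AgNO3 (acetone, rt) convert 8 into 8-[(1R,6S)-6-(iodoethynyl)-3,6-dimethylcyclohex-2-en-1-yl]-5,7-dimethoxy-2H-chromen-2-one F14. Diimide (2-nitrobenzenesulfonyl hydrazide, Et3N, THF/i-PrOH) reduces it cis to 8-[(1R,6S)-6-[(Z)-2-iodoethenyl]-3,6-dimethylcyclohex-2-en-1-yl]-5,7-dimethoxy-2H-chromen-2-one F15. Miyaura borylation of 9 (B2pin2, PdCl2(dppf), KOAc, dioxane, 80 °C) gives 5,7-dimethoxy-8-(4,4,5,5-tetramethyl-1,3,2-dioxaborolan-2-yl)-2H-chromen-2-one F16. Suzuki–Miyaura coupling of F15 with F16 (Pd(OAc)2, SPhos, K3PO4, THF/H2O, 40 °C) proceeds with retention of alkene geometry and should give 11.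

**Further compounds**

F1 | step 4 | (1S,2R)-2-[(tert-butyldimethylsilyl)oxy]-1,4-dimethylcyclohex-3-ene-1-carboxylic acid | OC(=O)[C@@]1(C)CCC(C)=C[C@H]1O[Si](C)(C)C(C)(C)C
F2 | step 4 | 3,5-dimethoxyphenyl (1S,2R)-2-[(tert-butyldimethylsilyl)oxy]-1,4-dimethylcyclohex-3-ene-1-carboxylate | COc1cc(OC)cc(OC(=O)[C@@]2(C)CCC(C)=C[C@H]2O[Si](C)(C)C(C)(C)C)c1
F3 | step 4 | (6aS,10aS)-1,3-dimethoxy-6a,9-dimethyl-6a,7,8,10a-tetrahydro-6H-benzo[c]chromen-6-one | COc1cc(OC)c2c(c1)OC(=O)[C@@]3(C)CCC(C)=C[C@@H]23
F4 | step 4 | (6aS,10aS)-1,3-dimethoxy-6a,9-dimethyl-6a,7,8,10a-tetrahydro-6H-benzo[c]chromen-6-ol (both anomers) | COc1cc(OC)c2c(c1)OC(O)[C@@]3(C)CCC(C)=C[C@@H]23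
F5 | step 4 | 2-[(1R,6S)-6-ethynyl-3,6-dimethylcyclohex-2-en-1-yl]-3,5-dimethoxyphenol | C#C[C@@]1(C)CCC(C)=C[C@H]1c1c(O)cc(OC)cc1OC
F6 | step 4 | 3-[(1R,6S)-6-ethynyl-3,6-dimethylcyclohex-2-en-1-yl]-2-hydroxy-4,6-dimethoxybenzaldehyde | C#C[C@@]1(C)CCC(C)=C[C@H]1c1c(O)c(C=O)c(OC)cc1OC
F7 | step 4 | ethyl 3-{3-[(1R,6S)-6-ethynyl-3,6-dimethylcyclohex-2-en-1-yl]-2-hydroxy-4,6-dimethoxyphenyl}prop-2-enoate (E and Z, not isolated) | C#C[C@@]1(C)CCC(C)=C[C@H]1c1c(O)c(C=CC(=O)OCC)c(OC)cc1OC
F8 | step 2 | (S)-1,4-dimethylcyclohex-3-ene-1-carbaldehyde | O=C[C@@]1(C)CCC(C)=CC1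
F9 | step 2 | (S)-4-ethynyl-1,4-dimethylcyclohex-1-ene | C#C[C@@]1(C)CCC(C)=CC1
F10 | step 2 | (4S)-4-ethynyl-1,4-dimethyl-7-oxabicyclo[4.1.0]heptane (both epoxide diastereomers) | C#C[C@@]1(C)CCC2(C)OC2C1
F11 | step 2 | (4S)-4-ethynyl-1,4-dimethyl-2-(phenylselanyl)cyclohexan-1-ol | C#C[C@@]1(C)CCC(C)(O)C([Se]c2ccccc2)C1
F12 | step 2 | (4S)-4-ethynyl-1,4-dimethyl-2-(phenylseleninyl)cyclohexan-1-ol (not isolated) | C#C[C@@]1(C)CCC(C)(O)C([Se](=O)c2ccccc2)C1
F13 | step 2 | (4S)-4-ethynyl-1,4-dimethylcyclohex-2-en-1-ol (both C1 epimers) | C#C[C@@]1(C)CCC(C)(O)C=C1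
F14 | step 7 | 8-[(1R,6S)-6-(iodoethynyl)-3,6-dimethylcyclohex-2-en-1-yl]-5,7-dimethoxy-2H-chromen-2-one | IC#C[C@@]1(C)CCC(C)=C[C@H]1c1c(OC)cc(OC)c2ccc(=O)oc12
F15 | step 7 | 8-[(1R,6S)-6-[(Z)-2-iodoethenyl]-3,6-dimethylcyclohex-2-en-1-yl]-5,7-dimethoxy-2H-chromen-2-one | I/C=C\[C@@]1(C)CCC(C)=C[C@H]1c1c(OC)cc(OC)c2ccc(=O)oc12
F16 | step 7 | 5,7-dimethoxy-8-(4,4,5,5-tetramethyl-1,3,2-dioxaborolan-2-yl)-2H-chromen-2-one | COc1cc(OC)c2ccc(=O)oc2c1B1OC(C)(C)C(C)(C)O1
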